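At early times the impurity and the free catalyst are the first pair to act, so my ladder of times starts there and climbs to the end of the run.

substrate 0.020 M; partner 0.900 equiv (fed, over 8.0 h); free catalyst 2 mol%; impurity 66 µM; time 6.0 d

    partner + free catalyst ⇌ catalyst intermediate A (K1 = 5.8 M⁻¹, k1 = 17 M⁻¹ min⁻¹)
    substrate + catalyst intermediate A ⇌ catalyst intermediate B (K2 = 4800 M⁻¹, k2 = 170 M⁻¹ min⁻¹)
    catalyst intermediate B ⇌ free catalyst + target (K3 = 0.046 M, k3 = 0.27 min⁻¹)
    target + free catalyst ⇌ isomer of the product + free catalyst, rate k4*[free catalyst]*[target] forward; the back reaction follows from the equilibrium constant (K4 = 0.33, k4 = 4.5 M⁻¹ min⁻¹)
    free catalyst + impurity → spent catalyst (k5 = 1600 M⁻¹ min⁻¹)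

* target at 6.0 d, in percent of the substrate charged
* isomer of the product at 6.0 d, in percent of the substrate charged
* amount of target if the flask were left three thousand times as long, in percent of the substrate charged

In this flask the impurity has a half-life of 1.08 min against the free catalyst as charged, and its charge equals 16.5% of the catalyst charged. Within the round, catalyst intermediate A has a half-life of 0.204 min against substrate as charged, and catalyst intermediate B releases target with a half-life of 2.57 min. Free catalyst, if it met the whole partner charge of 0.0180 M, has a half-life of 2.27 min, of like size to that release, so I name no single rate-limiting step. Higher up stand the 0.071 d of the partner pool on the charged catalyst, the 0.27 d of target turning into isomer, both by forward rate alone, and the feed of 8.0 h.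

Those are rates of one moment. Once the feed is over, as substrate and partner fall and the products rise, the back rates of the reversible steps gain on their forward rates. The top of the ladder is short against the 6.0 d allowed, so I expect thermodynamic control at the end.

I therefore carry the closing constant, the product of the first three equilibrium constants times one plus the isomer constant, 1700 M⁻¹: the value at which ([target]+[isomer])/([substrate][partner]) stops moving. Taking both charges less the amount turned over, and nothing held on the catalyst, I get 0.0158 M of products. Target is then 59.4% and isomer 19.6%. No listed step leaves this balance, so the long flask gives 59.4%.

The forecast gives 59.1%, 19.5% and 59.1%, with target less than mine, and says of the long flask: "Nothing drains the system at longer times".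

The simulation gives 59.1%, 19.5% and 59.1%. In this flask the round ran through the feed, and at 0.333 d target stood at 26.8%, with impurity at 0% of its charge and spent catalyst at 16.5% of the catalyst. By 3.00 d target read 59.0%, and at 60.0 d it read 59.1%, with substrate at 21.0% and partner at 12.2% of its charge still present at 6.00 d. Those readings give a quotient of 1700 M⁻¹, so this flask stops at its balance with both reactants present.

With 3.60 equiv of partner, the closing constant gives 0.0198 M of products: target 74.4%, isomer 24.5%, substrate 1.11%. That neighbour flask computes to 74.1%, 24.5% and 1.11%.

The constants belong to no real substance.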